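**Assumptions:** the SMILES is taken as the required absolute configuration; guaianolide numbering (C1–C15, primes for the ether-bridged half) is used in descriptions; cyclopentadiene is used freshly cracked from its dimer.

## Retrosynthetic overview

1. Anabsin ⇐ absinthin by Re(VII) syn-oxidative cyclisation (C10′–O to C4′, OH to C3′); absinthin ⇐ endo, head-to-head Diels–Alder dimerisation of the cyclopentadiene guaianolide monomer.
2. Monomer ⇐ Pd-catalysed methylation (C4–C15) of a lactone dienyl triflate, itself from a cis-fused bicyclic 4-oxo-6α,12-lactone.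
3. Seven-membered ring ⇐ Pd-catalysed umpolung allylation closing C1–C10 (sets C1 and C10) of a 4-hydroxycyclopentenone carrying the γ-lactone and a tethered methyl ketone.
4. That precursor ⇐ anti boron aldol (C5–C6) between (R)-4-(TBSO)cyclopentenone (from cyclopentadiene) and a (2S,3S)-aldehyde ester (from (S)-hydroxymethylbutenolide and a C4 bromo-ketone by Cu-catalysed conjugate addition, methylation and glycol cleavage), then desilylation/lactonisation.
5. Ring order: butenolide template (C7, C11) → ring A attached by aldol → γ-lactone → seven-membered ring → cyclopentadiene → norbornene (Diels–Alder) → oxolane bridge.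

## Route

**Step 1**
Reactants: 1, 4-bromobutan-2-one
Product: 2, 2-(2-bromoethyl)-2-methyl-1,3-dioxolane
Conditions: HOCH2CH2OH, p-TsOH (cat.), PhH, reflux (Dean–Stark)
Reagents that add atoms: ethylene glycol, OCCO
Why: Acid-catalysed ketalisation masks the ketone so the bromide can later be converted into a Grignard reagent.

**Step 2**
Reactants: 3, (S)-5-(hydroxymethyl)furan-2(5H)-one
Product: 4, (S)-5-{[(tert-butyldimethylsilyl)oxy]methyl}furan-2(5H)-one
Conditions: TBSCl, imidazole, CH2Cl2, 0 °C → rt
Reagents that add atoms: tert-butyldimethylsilyl chloride, CC(C)(C)[Si](C)(C)Cl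
Why: O-silylation gives the bulky CH2OTBS group that shields one face of the butenolide.

**Step 3**
Reactants: 4, the silylated butenolide; 2, the bromo ketal (converted in situ into its Grignard reagent)
Product: 5, (4S,5S)-5-{[(tert-butyldimethylsilyl)oxy]methyl}-4-[2-(2-methyl-1,3-dioxolan-2-yl)ethyl]dihydrofuran-2(3H)-one
Conditions: 2, Mg, THF, 25 °C; then CuBr·SMe2 (10 mol %), TMSCl, 4, THF, −78 °C; aq. NH4Cl
Reagents that add atoms: none
Why: Cu-catalysed conjugate addition of the Grignard reagent occurs anti to the CH2OTBS group (4,5-trans), setting C7.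

**Step 4**
Reactants: 5, the 4,5-trans lactone
Product: 6, (3S,4S,5S)-5-{[(tert-butyldimethylsilyl)oxy]methyl}-3-methyl-4-[2-(2-methyl-1,3-dioxolan-2-yl)ethyl]dihydrofuran-2(3H)-one
Conditions: LDA, THF, −78 °C; MeI, −78 → −40 °C
Reagents that add atoms: iodomethane, CI
Why: Lactone enolate alkylation occurs anti to the adjacent C4 side chain (3,4-trans), setting C11 as the natural 11S (α-methyl) centre.

**Step 5**
Reactants: 6, the methylated silyl ether
Product: 7, (3S,4S,5S)-5-(hydroxymethyl)-3-methyl-4-[2-(2-methyl-1,3-dioxolan-2-yl)ethyl]dihydrofuran-2(3H)-one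
Conditions: TBAF, AcOH, THF, 0 °C
Reagents that add atoms: none
Why: Buffered fluoride desilylation frees the primary alcohol without epimerisation or translactonisation.

**Step 6**
Reactants: 7, the hydroxymethyl lactone
Product: 8, (3S,4S)-5-hydroxy-3-methyl-4-(3-oxobutyl)dihydrofuran-2(3H)-one (lactol, anomeric mixture; ring form of the aldehydo acid)
Conditions: LiOH, THF/H2O, 0 °C; NaIO4, pH 7 buffer; then 1 M HCl, THF, rt
Reagents that add atoms: water, O
Why: Saponification exposes the vicinal diol, periodate (Malaprade) cleavage excises the template carbon to leave the C6 aldehyde, and acid closes the lactol and removes the dioxolane; C7 and C11 are untouched.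

**Step 7**
Reactants: 8, the lactol
Product: 9, methyl (2S,3S)-3-formyl-2-methyl-6-oxoheptanoate
Conditions: TMSCHN2, PhMe/MeOH, 0 °C
Reagents that add atoms: (trimethylsilyl)diazomethane, C[Si](C)(C)C=[N+]=[N-]
Why: O-methylation of the open carboxylic acid tautomer releases the free aldehyde needed for the aldol.

**Step 8**
Reactants: 10, cyclopenta-1,3-diene
Product: 11, cis-cyclopent-4-ene-1,3-diol (meso)
Conditions: O2, hν, rose bengal, thiourea, MeOH, −30 °C
Reagents that add atoms: dioxygen, O=O
Why: Singlet-oxygen [4+2] cycloaddition gives the endoperoxide, reduced in situ by thiourea to the cis diol.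

**Step 9**
Reactants: 11, the meso diol
Product: 12, cis-cyclopent-4-ene-1,3-diyl diacetate (meso)
Conditions: Ac2O, pyridine, DMAP (cat.), CH2Cl2, rt
Reagents that add atoms: acetic anhydride, CC(=O)OC(C)=O
Why: Exhaustive acetylation provides the substrate for enzymatic desymmetrisation.

**Step 10**
Reactants: 12, the meso diacetate
Product: 13, (1R,4S)-4-hydroxycyclopent-2-en-1-yl acetate
Conditions: electric-eel acetylcholinesterase, pH 6.9 phosphate buffer, rt
Reagents that add atoms: none
Why: Enantiotopos-selective enzymatic hydrolysis (desymmetrisation) sets the absolute configuration of ring A.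

**Step 11**
Reactants: 13, the monoacetate
Product: 14, (R)-4-oxocyclopent-2-en-1-yl acetate
Conditions: MnO2, CH2Cl2, rt
Reagents that add atoms: none
Why: Chemoselective allylic alcohol oxidation gives the enone; the acetate-bearing stereocentre is untouched.

**Step 12**
Reactants: 14, the acetoxy enone
Product: 15, (R)-4-hydroxycyclopent-2-en-1-one
Conditions: wheat-germ lipase, pH 5 phosphate buffer, rt
Reagents that add atoms: none
Why: Neutral enzymatic deacetylation avoids the β-elimination and racemisation that basic methanolysis causes.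

**Step 13**
Reactants: 15, the hydroxy enone
Product: 16, (R)-4-[(tert-butyldimethylsilyl)oxy]cyclopent-2-en-1-one
Conditions: TBSCl, imidazole, CH2Cl2, 0 °C
Reagents that add atoms: tert-butyldimethylsilyl chloride, CC(C)(C)[Si](C)(C)Cl
Why: O-silylation installs a bulky silyl ether that is a poor β-leaving group during enolisation, directs the aldol face, and is later removed by mildly acidic fluoride.

**Step 14**
Reactants: 16, the TBS-protected enone; 9, the aldehyde ester
Product: 17, methyl (2S,3S)-3-[(S)-{(1R,5S)-5-[(tert-butyldimethylsilyl)oxy]-2-oxocyclopent-3-en-1-yl}(hydroxy)methyl]-2-methyl-6-oxoheptanoate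
Conditions: 16, Cy2BCl, Et3N, Et2O, −78 °C; then 9, −78 → −20 °C; pH 7 buffer, MeOH, H2O2, 0 °C
Reagents that add atoms: none
Why: Boron-mediated aldol: the (E)-dicyclohexylboron enolate (α′ carbon = C5) reacts through a Zimmerman–Traxler chair on the face anti to the C1 OTBS group, giving the 5,6-anti aldol with H-5 cis to OTBS and the 6S carbinol; enolate control is expected to override the weak 1,2-induction of the aldehyde.

**Step 15**
Reactants: 17, the aldol
Product: 18, (3S,4S,5S)-5-[(1S,5S)-5-hydroxy-2-oxocyclopent-3-en-1-yl]-3-methyl-4-(3-oxobutyl)dihydrofuran-2(3H)-one (trans,trans-γ-lactone with the ring-A allylic alcohol free; same spatial arrangement as 17)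
Conditions: HF·pyridine, THF, 0 °C → rt; then PPTS (cat.), CH2Cl2, rt
Reagents that add atoms: none
Why: Fluoride desilylation frees the allylic C1–OH and the C6–OH lactonises onto the methyl ester (five-membered ring strongly favoured over the seven-membered alternative from C1–OH); this fixes the 6α,12-lactone early and removes the retro-aldol-prone free β-hydroxy ketone, with no stereocentre touched.

**Step 16**
Reactants: 18, the hydroxy enone lactone with tethered methyl ketone
Product: 19, cis-fused (1αH,5αH) bicyclo[5.3.0]dec-2-en-4-one (guaiane numbering) carrying the trans-fused 6α,12-γ-lactone (6βH, 7αH, 11α-CH3), 10β-OTMS and 10α-CH3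
Conditions: Pd(PPh3)4 (5 mol %), InI (2.5 equiv), THF (0.01 M), rt; then N-(trimethylsilyl)imidazole, rt
Reagents that add atoms: N-(trimethylsilyl)imidazole, C[Si](C)(C)n1ccnc1
Why: Proposed new method: Pd(0) (In(III)-assisted) ionises the allylic C1–OH to a 2-acyl π-allyl that In(I) reduces to a C3-bound allylindium (α-indio ketone), which adds through C1 to the tethered C10 ketone in a six-membered SE2′ chair. The tether at C5, rigidified by the trans lactone, forces cis ring fusion (H-1α); the ring-locked Z-allyl with the tether equatorial and CH3 axial puts the C10 oxygen cis to C2 (10β-O, 10α-Me); attack through C3 would need a strained bridged eight-membered ring. Closest known reaction types are Pd/In(I) or Pd/Et2Zn umpolung allylation of aldehydes with allylic alcohols and the γ-selective vinylogous Reformatsky addition; neither has been shown for a ketone acceptor in a seven-membered ring closure from a γ-hydroxy enone. The tertiary alkoxide is capped in situ as its TMS ether so that it cannot undergo retro-vinylogous aldol cleavage in the next, basic step.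

**Step 17**
Reactants: 19, the bicyclic enone lactone
Product: 20, the cross-conjugated dienyl triflate of 19 (C2=C3 and C4(OTf)=C5, C1 still sp3 with H-1α; lactone, 10β-OTMS and other centres as in 19)
Conditions: PhNTf2 (1.2 equiv), THF, −78 °C; KHMDS (1.1 equiv) added dropwise, −78 °C (in situ trap); pH 7 buffer
Reagents that add atoms: N-phenylbis(trifluoromethanesulfonimide), O=S(=O)(N(c1ccccc1)S(=O)(=O)C(F)(F)F)C(F)(F)F
Why: Kinetic α′-deprotonation at C5 and immediate O-triflation give the 2-triflyloxy-1,3-diene; adding base to the ketone/PhNTf2 mixture keeps the enolate concentration negligible so that β-elimination of the C6 lactone oxygen does not compete; the temporary C5 centre is deliberately erased and C1 is not deprotonated.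

**Step 18**
Reactants: 20, the silylated dienyl triflate
Product: 21, (3S,3aS,6S,6aR,9bS)-6-hydroxy-3,6-dimethyl-2-oxo-2,3,3a,4,5,6,6a,9b-octahydroazuleno[4,5-b]furan-9-yl trifluoromethanesulfonate
Conditions: HF·pyridine, THF, 0 °C
Reagents that add atoms: none
Why: Fluoride cleavage of the tertiary TMS ether frees the C10–OH; the vinyl triflate and lactone are inert to these conditions.

**Step 19**
Reactants: 21, the lactone dienyl triflate
Product: 22, (3S,3aS,6S,6aR,9bS)-6-hydroxy-3,6,9-trimethyl-3a,4,5,6,6a,9b-hexahydroazuleno[4,5-b]furan-2(3H)-one (cyclopentadiene monomer; used at once)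
Conditions: Pd(PPh3)4 (5 mol %), Me2Zn (3 equiv), THF, 0 °C → rt; cold aq. NH4Cl work-up, concentrate ≤ 0 °C
Reagents that add atoms: dimethylzinc, C[Zn]C
Why: Negishi cross-coupling of the vinyl triflate installs C15 and unveils the cyclopentadiene under neutral conditions; no stereocentre is affected.

**Step 20**
Reactants: 22, the cyclopentadiene monomer (diene partner); 22, a second molecule of the same monomer (dienophile partner)
Product: 23, (+)-absinthin
Conditions: neat, rt, dark, 10 d
Reagents that add atoms: none
Why: Diels–Alder dimerisation: the diene half is attacked anti to its C10′ substituent and the C2=C3 dienophile on its H-1 face, endo, bonding C2–C2′ and C3–C5′, which sets C2, C3, C2′ and C5′.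

**Step 21**
Reactants: 23, absinthin
Product: 24, anabsin
Conditions: Re2O7 (2.5 equiv), 2,6-lutidine, CH2Cl2, rt; then aq. NaHSO3
Reagents that add atoms: dirhenium heptoxide, O=[Re](=O)(=O)O[Re](=O)(=O)=O
Why: Re(VII) syn-oxidative cyclisation of a bishomoallylic tertiary alcohol: the C10′ perrhenate ester adds [3+2] across the strained C3′=C4′ bond from the exo face on which C10′ sits, delivering the ether oxygen to C4′ and an oxo oxygen to C3′ suprafacially (both exo, cis); the C10–OH of the other half has no alkene within reach and lutidine suppresses acid-catalysed hydroalkoxylation.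

## Compound list

1 | 4-bromobutan-2-one | CC(=O)CCBr | starting material
2 | 2-(2-bromoethyl)-2-methyl-1,3-dioxolane | CC1(CCBr)OCCO1 | intermediate
3 | (S)-5-(hydroxymethyl)furan-2(5H)-one | OC[C@H]1OC(=O)C=C1 | starting material
4 | (S)-5-{[(tert-butyldimethylsilyl)oxy]methyl}furan-2(5H)-one | CC(C)(C)[Si](C)(C)OC[C@H]1OC(=O)C=C1 | intermediate
5 | (4S,5S)-5-(TBSO-methyl)-4-[2-(2-methyl-1,3-dioxolan-2-yl)ethyl]dihydrofuran-2(3H)-one | CC(C)(C)[Si](C)(C)OC[C@H]1OC(=O)C[C@@H]1CCC2(C)OCCO2 | intermediate
6 | (3S,4S,5S)-5-(TBSO-methyl)-3-methyl-4-[2-(2-methyl-1,3-dioxolan-2-yl)ethyl]dihydrofuran-2(3H)-one | CC(C)(C)[Si](C)(C)OC[C@H]1OC(=O)[C@@H](C)[C@@H]1CCC2(C)OCCO2 | intermediate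
7 | (3S,4S,5S)-5-(hydroxymethyl)-3-methyl-4-[2-(2-methyl-1,3-dioxolan-2-yl)ethyl]dihydrofuran-2(3H)-one | OC[C@H]1OC(=O)[C@@H](C)[C@@H]1CCC2(C)OCCO2 | intermediate
8 | (3S,4S)-5-hydroxy-3-methyl-4-(3-oxobutyl)dihydrofuran-2(3H)-one (lactol) | OC1OC(=O)[C@@H](C)[C@@H]1CCC(C)=O | intermediate
9 | methyl (2S,3S)-3-formyl-2-methyl-6-oxoheptanoate | COC(=O)[C@@H](C)[C@@H](C=O)CCC(C)=O | intermediate
10 | cyclopenta-1,3-diene | C1=CCC=C1 | starting material
11 | cis-cyclopent-4-ene-1,3-diol | O[C@@H]1C=C[C@H](O)C1 | intermediate
12 | cis-cyclopent-4-ene-1,3-diyl diacetate | CC(=O)O[C@@H]1C=C[C@H](OC(C)=O)C1 | intermediate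
13 | (1R,4S)-4-hydroxycyclopent-2-en-1-yl acetate | O[C@@H]1C=C[C@H](OC(C)=O)C1 | intermediate
14 | (R)-4-oxocyclopent-2-en-1-yl acetate | O=C1C=C[C@H](OC(C)=O)C1 | intermediate
15 | (R)-4-hydroxycyclopent-2-en-1-one | O=C1C=C[C@H](O)C1 | intermediate
16 | (R)-4-[(tert-butyldimethylsilyl)oxy]cyclopent-2-en-1-one | O=C1C=C[C@H](O[Si](C)(C)C(C)(C)C)C1 | intermediate
17 | methyl (2S,3S)-3-[(S)-{(1R,5S)-5-(TBSO)-2-oxocyclopent-3-en-1-yl}(hydroxy)methyl]-2-methyl-6-oxoheptanoate | O=C1C=C[C@H](O[Si](C)(C)C(C)(C)C)[C@H]1[C@@H](O)[C@@H](CCC(C)=O)[C@H](C)C(=O)OC | intermediate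
18 | (3S,4S,5S)-5-[(1S,5S)-5-hydroxy-2-oxocyclopent-3-en-1-yl]-3-methyl-4-(3-oxobutyl)dihydrofuran-2(3H)-one | O=C1C=C[C@H](O)[C@H]1[C@H]2OC(=O)[C@@H](C)[C@@H]2CCC(C)=O | intermediate
19 | cis-fused bicyclic enone 6α,12-lactone (1αH, 5αH, 6βH, 7αH, 11α-Me, 10β-OTMS, 10α-Me) | O=C1C=C[C@@H]2[C@H]1[C@H]3OC(=O)[C@@H](C)[C@@H]3CC[C@]2(C)O[Si](C)(C)C | intermediate
20 | dienyl triflate of 19 (C2=C3, C4(OTf)=C5; 10β-OTMS) | O=S(=O)(OC1=C2[C@H]3OC(=O)[C@@H](C)[C@@H]3CC[C@](C)(O[Si](C)(C)C)[C@@H]2C=C1)C(F)(F)F | intermediate
21 | (3S,3aS,6S,6aR,9bS)-6-hydroxy-3,6-dimethyl-2-oxo-2,3,3a,4,5,6,6a,9b-octahydroazuleno[4,5-b]furan-9-yl triflate | O=S(=O)(OC1=C2[C@H]3OC(=O)[C@@H](C)[C@@H]3CC[C@](C)(O)[C@@H]2C=C1)C(F)(F)F | intermediate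
22 | (3S,3aS,6S,6aR,9bS)-6-hydroxy-3,6,9-trimethyl-3a,4,5,6,6a,9b-hexahydroazuleno[4,5-b]furan-2(3H)-one (monomer) | CC1=C2[C@H]3OC(=O)[C@@H](C)[C@@H]3CC[C@](C)(O)[C@@H]2C=C1 | intermediate
23 | (+)-absinthin | CC1=C2[C@H]3OC(=O)[C@@H](C)[C@@H]3CC[C@](C)(O)[C@@H]2[C@H]2[C@@H]3[C@@H]4[C@@]([C@H]5OC(=O)[C@@H](C)[C@@H]5CC[C@]4(C)O)(C(C)=C3)[C@@H]12 | intermediate
24 | anabsin | CC1=C2[C@H]3OC(=O)[C@@H](C)[C@@H]3CC[C@](C)(O)[C@@H]2[C@H]2[C@@H]3[C@@H]4[C@]5([C@H]6OC(=O)[C@@H](C)[C@@H]6CC[C@]4(C)O[C@@]5(C)[C@H]3O)[C@@H]12 | target

## Summary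

Total step count: 21.

Longest linear sequence: 14 steps (3 → 24 via steps 2–7 and 14–21; the branches from 10, steps 8–13 then 14–21, and from 1, steps 1, 3–7 then 14–21, are also 14). This is two thirds of the total.

Three steps most likely to fail:

- **Step 16 (proposed Pd/In umpolung ring closure).** Risks are redox isomerisation or simple reduction of the γ-hydroxy enone and sluggish ketone addition. Fallback with known chemistry: convert the allylic alcohol 18 into the allylic bromide (CBr4/PPh3) and close the ring by a stoichiometric Zn (vinylogous Reformatsky) or CrCl2 (Nozaki–Hiyama) Barbier allylation, which passes through the same six-membered transition state.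
- **Step 17 (enol triflation next to the lactone oxygen).** The C5 enolate carries a β-acyloxy group at C6 and may eliminate to the 5,6-enone acid despite the in situ trap. Fallback: defer lactonisation. Protect ring A as a PMB ether instead of TBS, silylate the aldol C6–OH (TESOTf), remove PMB (DDQ), close the ring, triflate the β-silyloxy ketone (a non-leaving C6–OTES), then desilylate and lactonise with HF·pyridine/PPTS. This costs one extra linear step.
- **Step 21 (Re(VII) oxidative cyclisation).** Risks are competing acid-catalysed hydroalkoxylation to anabsinthin, delivery of the ether oxygen to C3′ instead of C4′, and over-oxidation. Fallback: a two-step route — hydroxyl-directed exo epoxidation of the norbornene (DMDO), then Lewis-acid (Sc(OTf)3, −78 °C) ionisation at the tertiary C4′ and capture by the syn C10′–OH with retention. This passes through the same C4′ cation as the acid-induced absinthin → anabsinthin etherification and gives the same cis hydroxy ether.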